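**Strategy.** Atoms are numbered in target SMILES order. Opening the cyclohexene at C10=C11 (aldol retron) exposes a C23 ketone and a C11 aldehyde placed 1,5 across C21–C22–C12 of the cis-fused cyclopentane (C16–C17–C18–C21–C22)/γ-lactone (C12–C13–O15–C16–C22). One photochemical operation builds that array: the enol double bond C21=C11 of a 2-formyl ketone adds across a tethered butenolide (C22=C12), forming C21–C22 and C11–C12, and the cyclobutanol then fragments by retro-aldol. The precursor is a mevalonate-derived chain: tertiary silyl ether at C18, (R)-butenolide at C16, and the acetyl/oxymethylene pair on C21, with the enol fixed as a benzyl ether so that only this double bond can react.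

Key step: step 9

Remarks on the chemistry:
- In all bi- and tricyclic compounds H12, H16, H21 and H22 are mutually cis (convex face); the C18 methyl lies on that face and the C18 oxygen on the concave face.
- Assumption: (R)-BINAP in step 16 and the Josiphos enantiomer in the fallback to step 12 are the ones the usual facial models predict for the stated face; the mirror-image ligand is used if the sense proves opposite.
- Enamine, vinylogous amide and enol ether geometries are immaterial and drawn as one isomer; C11 in 15, 16 and 18 and the lactol carbon of 25 are transient and left undefined.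

**Step 1**
Reactants: 1 (R)-mevalonolactone
Product: 2 (4R)-4-(tert-butyldimethylsilyloxy)-4-methyloxan-2-one
Conditions: TBSOTf, 2,6-lutidine, CH2Cl2, 0 °C
Reagents that add atoms: tert-butyldimethylsilyl triflate, CC(C)(C)[Si](C)(C)OS(=O)(=O)C(F)(F)F
Why: Silyl triflate/2,6-lutidine silylation of the hindered tertiary alcohol; C18 comes unchanged from the chiral pool, and the robust TBS ether is chosen because this oxygen later sits β to carbonyl groups and must survive acid, mild base and hydrogenation.

**Step 2**
Reactants: 2 (4R)-4-(tert-butyldimethylsilyloxy)-4-methyloxan-2-one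
Product: 3 (3R)-3-(tert-butyldimethylsilyloxy)-5-hydroxy-N-methoxy-N,3-dimethylpentanamide
Conditions: MeNH(OMe)·HCl, AlMe3, CH2Cl2, 0 °C → rt; Rochelle salt work-up
Reagents that add atoms: N,O-dimethylhydroxylamine hydrochloride, CNOC.Cl
Why: Weinreb amidation of the lactone with the chloroaluminium amide opens the ring under non-basic conditions (no elimination of the β-silyloxy group) and differentiates the two arms, the acyl carbon (future C16) as the N-methoxy-N-methylamide and the primary alcohol (future C11).

**Step 3**
Reactants: 3 (3R)-3-(tert-butyldimethylsilyloxy)-5-hydroxy-N-methoxy-N,3-dimethylpentanamide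
Product: 4 (3R)-3-(tert-butyldimethylsilyloxy)-N-methoxy-N,3-dimethyl-5-oxopentanamide
Conditions: Dess–Martin periodinane, NaHCO3, CH2Cl2, 0 °C → rt
Reagents that add atoms: none
Why: Dess–Martin oxidation of the primary alcohol under bicarbonate buffer should give the β-silyloxy aldehyde without elimination or over-oxidation; the Weinreb amide is inert.

**Step 4**
Reactants: 4 (3R)-3-(tert-butyldimethylsilyloxy)-N-methoxy-N,3-dimethyl-5-oxopentanamide; 5 acetyl chloride
Product: 7 C21-acetylated enamine (vinylogous amide) 4-acetyl-3-(tert-butyldimethylsilyloxy)-N-methoxy-N,3-dimethyl-5-(morpholin-4-yl)pent-4-enamide (C18 as in 2), via morpholine enamine 6 (not isolated)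
Conditions: morpholine, 4 Å MS, CH2Cl2, rt; then Et3N, AcCl, 0 °C → rt
Reagents that add atoms: morpholine, C1COCCN1; acetyl chloride (5), CC(=O)Cl
Why: Stork enamine acylation: the aldehyde has a single α-carbon (C21), so C-acetylation of its morpholine enamine is regiochemically unambiguous, and the resulting vinylogous amide is a stable, non-acidic mask for the 2-formyl ketone during steps 5 to 7.

**Step 5**
Reactants: 7 vinylogous amide Weinreb amide; 8 triethyl orthopropiolate (3,3,3-triethoxyprop-1-yne)
Product: 9 ynone ortho ester (C16 ketone flanked by C17H2 and the C22≡C12–C(OEt)3 alkyne)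
Conditions: 8, nBuLi, THF, −78 °C; then 7, −78 → −20 °C; aq. NaHCO3
Reagents that add atoms: 3,3,3-triethoxyprop-1-yne (8), C#CC(OCC)(OCC)OCC
Why: Weinreb ketone synthesis: the lithium acetylide adds once to the N-methoxy-N-methylamide (stable chelated tetrahedral intermediate), the electron-rich vinylogous amide carbonyl does not compete at low temperature, and the ortho ester keeps the ynone from being a doubly activated Michael acceptor.

**Step 6**
Reactants: 9 ynone ortho ester
Product: 10 (16R)-propargylic alcohol
Conditions: Ru[(R,R)-TsDPEN](p-cymene) (1 mol%), iPrOH, rt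
Reagents that add atoms: none
Why: Noyori asymmetric transfer hydrogenation of an α,β-acetylenic ketone: the (R,R)-catalyst delivers hydride to the carbonyl face that gives the (R)-propargylic alcohol (alkynyl ranked above alkyl), so C16 is set by the catalyst and not by the remote C18 centre; the base-free catalyst spares the ortho ester and the vinylogous amide.

**Step 7**
Reactants: 10 (16R)-propargylic alcohol
Product: 13 chelated enol of the 2-formyl ketone tethered to the (R)-butenolide (free hydroxymethylene ketone), via Z-allylic alcohol ortho ester 11 (not isolated), via butenolide vinylogous amide 12 (not isolated)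
Conditions: H2 (1 atm), Lindlar catalyst (Pd/CaCO3, Pb(OAc)2-poisoned), quinoline, EtOAc, rt; filter; then 1 M aq. HCl, THF, rt
Reagents that add atoms: water, O
Why: Lindlar semi-hydrogenation gives the (Z)-alkene, and aqueous acid then hydrolyses the ortho ester to the carboxyl level, which lactonises with the cis-disposed C16 hydroxyl to the butenolide (C16 retained), and hydrolyses the vinylogous amide to the 2-formyl ketone enol; the medium stays acidic so the dicarbonyl is never deprotonated next to the butenolide, to which its enolate could add thermally.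

**Step 8**
Reactants: 13 free hydroxymethylene ketone butenolide
Product: 14 benzyl enol ether (benzyloxymethylene ketone) of 13
Conditions: BnOH, PPTS (cat.), benzene, 4 Å MS, 50 °C
Reagents that add atoms: benzyl alcohol, OCc1ccccc1
Why: Acid-catalysed enol etherification of a hydroxymethylene ketone (alcohol adds to the aldehyde carbon C11, water is lost) fixes the enol double bond at C21=C11 whatever the tautomer ratio or the strain of the chelated enol next to quaternary C18; benzyl is chosen because it can be removed by hydrogenolysis once the butenolide alkene has been consumed.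

**Step 9**
Reactants: 14 benzyl enol ether
Product: 17 cyclopenta-fused α-formyl γ-lactone methyl ketone (C11 aldehyde on C12, C23 acetyl on C21, C18 OTBS), via cyclobutane benzyl ether 15 (not isolated), via cyclobutanol 16 (not isolated)
Conditions: hν (λ ≥ 300 nm, Pyrex, medium-pressure Hg lamp), degassed MeCN (5 mM), rt; concentrate; then H2 (1 atm), Pd/C, EtOAc, rt
Reagents that add atoms: none
Why: Excitation of the β-benzyloxy enone, the only chromophore above 300 nm, should give its triplet, which bonds C21 to the butenolide β-carbon C22 and then collapses the 1,4-diradical (α-oxy radical at C11, α-acyl radical at C12) to cyclobutane 15; hydrogenolysis of the benzyl ether frees cyclobutanol 16, whose strained β-hydroxy ketone opens by retro-aldol (C21–C11 cleavage) to the C11 aldehyde and the C23 ketone. The closest known reaction type is the de Mayo reaction in its protected-enol form (intramolecular enone–alkene [2+2] photocycloaddition, unmasking, retro-aldol). The cyclopentane C16–C17–C18–C21–C22 closes in 5-exo fashion as the three-atom tether dictates (rule of five), so the straight and not the crossed adduct forms, and the transient cyclobutane closes by diradical recombination. C22 is fixed by the tether from C16, which reaches only the butenolide face syn to C17 (cis-fused bicyclic lactone); C12 is fixed by the necessarily cis-fused cyclobutane and keeps its C11–C12 bond through the fragmentation; C21 is set when the enol released by the retro-aldol is protonated on the convex face, and it stays correctable as a ketone α-centre. The step needs control over which enol double bond reacts and over what is excited: the benzyl ether pins the enol at C21=C11, the butenolide is transparent at this wavelength, and no other alkene is present.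

**Step 10**
Reactants: 17 keto aldehyde
Product: 19 tricyclic cyclohexenone (C23 ketone, C10=C11), via aldol adduct 18 (not isolated)
Conditions: piperidine (0.3 equiv), AcOH (0.3 equiv), benzene, 60 °C
Reagents that add atoms: none
Why: Intramolecular aldol condensation under amine–acid (Knoevenagel-type) catalysis: C10 of the methyl ketone adds to the C11 formyl group in a 6-(enolexo)-exo-trig closure and water is lost toward conjugation with the C23 ketone; C21 and C12 are enolisable and should settle into the all-cis fusion around C22, the only low-strain arrangement of the three rings, while the near-neutral medium avoids β-elimination of the C18 silyloxy group.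

**Step 11**
Reactants: 19 tricyclic cyclohexenone
Product: 20 α-iodoenone (iodine on C10)
Conditions: I2, pyridine, CH2Cl2, 0 °C → rt
Reagents that add atoms: iodine, II
Why: α-Iodination of a cyclic enone with I2/pyridine (conjugate addition of pyridine, iodination at C10, elimination); the iodide is the later Heck handle and a steric control element in step 12, and pyridine is too weak a base to disturb C12 or C21.

**Step 12**
Reactants: 20 α-iodoenone; 21 allyl methoxymethyl ether
Product: 22 tertiary alcohol with C23(OH)–C28H(OMOM)–CH=CH2 (C28 on the convex face, 28S)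
Conditions: 21, sBuLi, THF, −78 °C; Et2AlCl, −78 °C; then 20, −78 °C
Reagents that add atoms: 3-(methoxymethoxy)prop-1-ene (21), C=CCOCOC
Why: Addition of a (Z)-γ-alkoxyallylaluminium reagent to a ketone through a Zimmerman–Traxler chair forms C23–C28 with allylic transposition; attack comes from the convex face (the concave face is blocked by the C18 silyloxy group and the folded rings), and because aluminium binds the carbonyl lone pair remote from the C10–I bond, C10 sits equatorial in the chair and the axial OMOM group of the (Z)-reagent should end syn to C10; the reagent is weakly basic, which spares the acidic C12–H.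

**Step 13**
Reactants: 22 homoallylic tertiary alcohol MOM ether
Product: 24 1,4-diol (C25 primary alcohol, C23 tertiary alcohol), via B-alkyl-9-BBN 23 (not isolated)
Conditions: 9-BBN, THF, 0 °C → rt; then NaBO3·4H2O, THF/H2O, rt
Reagents that add atoms: sodium perborate, [Na+].[O-]B1OO1
Why: Hydroboration–oxidation: 9-BBN adds anti-Markovnikov to the only monosubstituted alkene (the iodoalkene is trisubstituted and electron-poor) and perborate oxidises the C–B bond under mild conditions that leave the lactone alone; no stereocentre is formed.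

**Step 14**
Reactants: 24 1,4-diol
Product: 26 spiro γ-lactone with C28 OMOM and C10 iodide, via lactol 25 (not isolated)
Conditions: TEMPO (0.2 equiv), PhI(OAc)2, CH2Cl2, rt
Reagents that add atoms: none
Why: Oxidative lactonisation of a 1,4-diol: TEMPO/PhI(OAc)2 oxidises the primary alcohol to the aldehyde, the tertiary C23 hydroxyl traps it as the lactol, and a second oxidation gives the lactone; stereocentres are untouched.

**Step 15**
Reactants: 26 iodo spirolactone; 27 methyl acrylate
Product: 28 (E)-dienoate (C10–C4H=C5H–CO2Me)
Conditions: Pd(OAc)2 (10 mol%), Bu4NCl, NaHCO3, DMF, 50 °C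
Reagents that add atoms: methyl acrylate (27), C=CC(=O)OC
Why: Heck reaction of the alkenyl iodide with methyl acrylate under ligand-free phase-transfer conditions: syn carbopalladation and syn β-hydride elimination give the (E)-dienoate; no stereocentre is formed.

**Step 16**
Reactants: 28 (E)-dienoate; 29 isopropenylboronic acid pinacol ester
Product: 30 bis-protected target (C28 OMOM, C18 OTBS, 4S)
Conditions: [Rh(OH)(cod)]2 (3 mol%), (R)-BINAP (7 mol%), dioxane/H2O (10:1), 50 °C
Reagents that add atoms: 4,4,5,5-tetramethyl-2-(prop-1-en-2-yl)-1,3,2-dioxaborolane (29), CC(=C)B1OC(C)(C)C(C)(C)O1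
Why: Hayashi–Miyaura rhodium-catalysed asymmetric 1,4-addition of an alkenylboron reagent to an (E)-enoate: the BINAP ligand directs isopropenyl to the Re face of C4 (4S), 1,6-addition is disfavoured because the δ-carbon C11 is a ring carbon next to fully substituted C10, and the base-free hydroxo-rhodium conditions leave lactones, acetal and silyl ether alone.

**Step 17**
Reactants: 30 bis-protected target
Product: 32 CNP0148106.2 (target), via C18 TBS ether 31 (not isolated)
Conditions: Me2BBr, CH2Cl2, −78 °C; aq. NaHCO3; then 48% aq. HF, MeCN, 0 °C → rt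
Reagents that add atoms: none
Why: Dimethylboron bromide cleaves the methoxymethyl acetal at −78 °C without touching esters, lactones or alkenes, and aqueous HF then removes the tertiary TBS ether (fluoride-driven Si–O cleavage); no stereocentre is affected.

**Compound list**

1 | (R)-mevalonolactone | O=C1C[C@](C)(O)CCO1 | starting material
2 | (4R)-4-(tert-butyldimethylsilyloxy)-4-methyloxan-2-one | O=C1C[C@](C)(O[Si](C)(C)C(C)(C)C)CCO1 | intermediate
3 | (3R)-3-(tert-butyldimethylsilyloxy)-5-hydroxy-N-methoxy-N,3-dimethylpentanamide | OCC[C@@](C)(O[Si](C)(C)C(C)(C)C)CC(=O)N(C)OC | intermediate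
4 | (3R)-3-(tert-butyldimethylsilyloxy)-N-methoxy-N,3-dimethyl-5-oxopentanamide | O=CC[C@@](C)(O[Si](C)(C)C(C)(C)C)CC(=O)N(C)OC | intermediate
5 | acetyl chloride | CC(=O)Cl | starting material
6 | morpholine enamine of 4 (E) | O=C(C[C@](C)(O[Si](C)(C)C(C)(C)C)/C=C/N1CCOCC1)N(C)OC | intermediate
7 | vinylogous amide: 4-acetyl-3-(tert-butyldimethylsilyloxy)-N-methoxy-N,3-dimethyl-5-(morpholin-4-yl)pent-4-enamide, C18 as in 2 | CC(=O)/C(=C\N1CCOCC1)[C@@](C)(O[Si](C)(C)C(C)(C)C)CC(=O)N(C)OC | intermediate
8 | triethyl orthopropiolate (3,3,3-triethoxyprop-1-yne) | C#CC(OCC)(OCC)OCC | starting material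
9 | ynone ortho ester (C16 ketone, C22≡C12, C13 as triethyl ortho ester) | CC(=O)/C(=C\N1CCOCC1)[C@@](C)(O[Si](C)(C)C(C)(C)C)CC(=O)C#CC(OCC)(OCC)OCC | intermediate
10 | (16R)-propargylic alcohol from 9 | CC(=O)/C(=C\N1CCOCC1)[C@@](C)(O[Si](C)(C)C(C)(C)C)C[C@@H](O)C#CC(OCC)(OCC)OCC | intermediate
11 | (Z)-allylic alcohol ortho ester (16R) | CC(=O)/C(=C\N1CCOCC1)[C@@](C)(O[Si](C)(C)C(C)(C)C)C[C@@H](O)/C=C\C(OCC)(OCC)OCC | intermediate
12 | (R)-butenolide carrying the vinylogous amide | CC(=O)/C(=C\N1CCOCC1)[C@@](C)(O[Si](C)(C)C(C)(C)C)C[C@H]2OC(=O)C=C2 | intermediate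
13 | chelated enol of the 2-formyl ketone tethered to the (R)-butenolide, C18 OTBS | CC(=O)/C(=C\O)[C@@](C)(O[Si](C)(C)C(C)(C)C)C[C@H]1OC(=O)C=C1 | intermediate
14 | benzyl enol ether of 13 (benzyloxymethylene ketone) | CC(=O)/C(=C\OCc1ccccc1)[C@@](C)(O[Si](C)(C)C(C)(C)C)C[C@H]2OC(=O)C=C2 | intermediate
15 | photoadduct: cyclobutane (C21–C22–C12–C11) fused to cyclopentane and γ-lactone, C11 OBn, acetyl on C21 cis to H22 | CC(=O)[C@]12C(OCc4ccccc4)[C@@H]3C(=O)O[C@@H]([C@H]23)C[C@]1(C)O[Si](C)(C)C(C)(C)C | intermediate
16 | cyclobutanol from 15 | CC(=O)[C@]12C(O)[C@@H]3C(=O)O[C@@H]([C@H]23)C[C@]1(C)O[Si](C)(C)C(C)(C)C | intermediate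
17 | cyclopenta-fused α-formyl γ-lactone methyl ketone (largely enolised at C12–C11) | O=C[C@@H]1C(=O)O[C@@H]2C[C@](C)(O[Si](C)(C)C(C)(C)C)[C@@H]([C@H]12)C(C)=O | intermediate
18 | aldol adduct (C11 hydroxyl, C23 ketone) | C1C(O)[C@@H]2C(=O)O[C@@H]3C[C@](C)(O[Si](C)(C)C(C)(C)C)[C@@H]([C@H]23)C1=O | intermediate
19 | tricyclic cyclohexenone (C23=O, C10=C11) | C1=C[C@@H]2C(=O)O[C@@H]3C[C@](C)(O[Si](C)(C)C(C)(C)C)[C@@H]([C@H]23)C1=O | intermediate
20 | α-iodoenone (C10–I) | IC1=C[C@@H]2C(=O)O[C@@H]3C[C@](C)(O[Si](C)(C)C(C)(C)C)[C@@H]([C@H]23)C1=O | intermediate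
21 | allyl methoxymethyl ether | C=CCOCOC | starting material
22 | C23 tertiary alcohol with (28S)-C28H(OMOM)–CH=CH2, C28 on the convex face | IC1=C[C@@H]2C(=O)O[C@@H]3C[C@](C)(O[Si](C)(C)C(C)(C)C)[C@@H]([C@H]23)[C@@]1(O)[C@@H](OCOC)C=C | intermediate
23 | B-alkyl-9-BBN from 22 | IC1=C[C@@H]2C(=O)O[C@@H]3C[C@](C)(O[Si](C)(C)C(C)(C)C)[C@@H]([C@H]23)[C@@]1(O)[C@@H](OCOC)CCB4C5CCCC4CCC5 | intermediate
24 | 1,4-diol (C25 primary OH, C23 tertiary OH, C28 OMOM) | IC1=C[C@@H]2C(=O)O[C@@H]3C[C@](C)(O[Si](C)(C)C(C)(C)C)[C@@H]([C@H]23)[C@@]1(O)[C@@H](OCOC)CCO | intermediate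
25 | spiro lactol | IC1=C[C@@H]2C(=O)O[C@@H]3C[C@](C)(O[Si](C)(C)C(C)(C)C)[C@@H]([C@H]23)[C@]12OC(O)C[C@@H]2OCOC | intermediate
26 | spiro γ-lactone, C28 OMOM syn to C10, C10–I, C18 OTBS | IC1=C[C@@H]2C(=O)O[C@@H]3C[C@](C)(O[Si](C)(C)C(C)(C)C)[C@@H]([C@H]23)[C@]12OC(=O)C[C@@H]2OCOC | intermediate
27 | methyl acrylate | C=CC(=O)OC | starting material
28 | (E)-dienoate on C10 | COC(=O)/C=C/C1=C[C@@H]2C(=O)O[C@@H]3C[C@](C)(O[Si](C)(C)C(C)(C)C)[C@@H]([C@H]23)[C@]12OC(=O)C[C@@H]2OCOC | intermediate
29 | isopropenylboronic acid pinacol ester | CC(=C)B1OC(C)(C)C(C)(C)O1 | starting material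
30 | bis-protected target (4S; C28 OMOM; C18 OTBS) | C=C(C)[C@H](CC(=O)OC)C1=C[C@@H]2C(=O)O[C@@H]3C[C@](C)(O[Si](C)(C)C(C)(C)C)[C@@H]([C@H]23)[C@]12OC(=O)C[C@@H]2OCOC | intermediate
31 | C18 TBS ether of the target | C=C(C)[C@H](CC(=O)OC)C1=C[C@@H]2C(=O)O[C@@H]3C[C@](C)(O[Si](C)(C)C(C)(C)C)[C@@H]([C@H]23)[C@]12OC(=O)C[C@@H]2O | intermediate
32 | CNP0148106.2 | C=C(C)[C@H](CC(=O)OC)C1=C[C@@H]2C(=O)O[C@@H]3C[C@](C)(O)[C@@H]([C@H]23)[C@]12OC(=O)C[C@@H]2O | target

**Totals.** 17 steps; the longest linear sequence is 17 steps (1 → 32); 5, 8, 21, 27 and 29 are bought.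

**Steps most likely to fail**

Step 9. The triplet alkoxyenone may lose its energy by twisting about C21=C11 faster than it bonds to the butenolide, because C21 must become a quaternary centre next to quaternary C18; first bonding at the wrong termini would give crossed or cleaved material. The fallback replaces light by anion chemistry. Starting from 13, a weak base (Et3N, MeCN, 0 °C) that deprotonates only the dicarbonyl should trigger 5-exo Michael addition of C21 to C22. This gives the 2-acetyl-2-formyl Michael adduct F1 as its lactone enolate. That enolate adds to the formyl group (C12 to C11), and the cyclobutanolate (the alkoxide of 16) fragments with 1,3-formyl migration, the classical abnormal Michael course. Acidification returns the route at 17.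

Step 12. Proton transfer from the acidic C12–H to the allylmetal may outrun addition to the hindered C23 ketone, or a loosely organised transition state may erode control at C28. The fallback builds the spirolactone by alkynylation and sets C28 afterwards. From 20, the cerium acetylide of 8 (nBuLi, CeCl3, THF, −78 °C) should add to the convex face to give the propargylic alcohol ortho ester F2. Lindlar semi-hydrogenation gives the Z-allylic alcohol F3, and mild aqueous acid closes it to the spirobutenolide F4. Copper-catalysed enantioselective β-borylation (CuCl, Josiphos, NaOtBu, B2pin2, MeOH) gives the C28 boronate F5, with the ligand enantiomer that delivers boron to the C28 face syn to C10. Perborate oxidation gives the hydroxy lactone F6, and MOMCl/iPr2NEt brings the route back at 26.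

Step 16. Insertion at the hindered β-carbon C4 may be slow against protodeboronation, or the ligand may be mismatched with the substrate and give poor facial selectivity. The fallback uses a stoichiometric auxiliary. From 26, Heck coupling with (R)-3-acryloyl-4-phenyloxazolidin-2-one should give the dienoyl imide F7. Isopropenylmagnesium bromide/CuBr·SMe2 (THF, −40 °C) adds to the chelated s-cis imide anti to the phenyl group, that is to the Re face of C4, giving the adduct F8. MeOMgBr in MeOH exchanges the auxiliary for the methyl ester and returns the route at 30.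

**Further compounds**

F1 | step 9 | 2-acetyl-2-formyl cyclopentane cis-fused to the γ-lactone (Michael adduct, C21 undefined) | CC(=O)C1(C=O)[C@@H]2CC(=O)O[C@@H]2C[C@]1(C)O[Si](C)(C)C(C)(C)C
F2 | step 12 | C23 propargylic alcohol ortho ester | IC1=C[C@@H]2C(=O)O[C@@H]3C[C@](C)(O[Si](C)(C)C(C)(C)C)[C@@H]([C@H]23)[C@@]1(O)C#CC(OCC)(OCC)OCC
F3 | step 12 | Z-allylic alcohol ortho ester | IC1=C[C@@H]2C(=O)O[C@@H]3C[C@](C)(O[Si](C)(C)C(C)(C)C)[C@@H]([C@H]23)[C@@]1(O)/C=C\C(OCC)(OCC)OCC
F4 | step 12 | spirobutenolide | IC1=C[C@@H]2C(=O)O[C@@H]3C[C@](C)(O[Si](C)(C)C(C)(C)C)[C@@H]([C@H]23)[C@]12OC(=O)C=C2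
F5 | step 12 | C28 pinacol boronate of the spirolactone | IC1=C[C@@H]2C(=O)O[C@@H]3C[C@](C)(O[Si](C)(C)C(C)(C)C)[C@@H]([C@H]23)[C@]12OC(=O)C[C@@H]2B4OC(C)(C)C(C)(C)O4
F6 | step 12 | (28S)-hydroxy spirolactone iodide | IC1=C[C@@H]2C(=O)O[C@@H]3C[C@](C)(O[Si](C)(C)C(C)(C)C)[C@@H]([C@H]23)[C@]12OC(=O)C[C@@H]2O
F7 | step 16 | dienoyl imide of (R)-4-phenyloxazolidin-2-one | O=C(/C=C/C1=C[C@@H]2C(=O)O[C@@H]3C[C@](C)(O[Si](C)(C)C(C)(C)C)[C@@H]([C@H]23)[C@]12OC(=O)C[C@@H]2OCOC)N4C(=O)OC[C@H]4c5ccccc5
F8 | step 16 | (4S)-isopropenyl adduct imide | C=C(C)[C@H](CC(=O)N4C(=O)OC[C@H]4c5ccccc5)C1=C[C@@H]2C(=O)O[C@@H]3C[C@](C)(O[Si](C)(C)C(C)(C)C)[C@@H]([C@H]23)[C@]12OC(=O)C[C@@H]2OCOC
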